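The ring C1 carbinol of the target sits homoallylic to the C3–C4 bond that carries chlorine and bromine. The halogens are therefore traced back to a C3=C4 alkene, and the resulting 4-methylcyclohex-3-en-1-ol unit to a thujane-type 2-methylbicyclo[3.1.0]hexan-2-ol. In the key step acid ionises this tertiary cyclopropylcarbinol, the bond shared by the two rings breaks with ring expansion to the cyclohexene, and water takes the quaternary carbon with inversion, setting C1 in one operation. The precursor is a single (1S,5S) enantiomer carrying an inert silyloxymethyl group at the ring-fusion carbon, made from a resolved terminal epoxide; that group later becomes the carboxyl tether and the side-chain attachment point.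

Key step: step 9

Remark 1: cyclohexane intermediates are numbered as in the target (C1 carbinol, C3 chlorine-bearing, C4 bromine- and methyl-bearing carbon); in the bicyclo[3.1.0]hexanes C1 is the cyclopropane CH, C2 the carbinol or carbonyl carbon, C5 the quaternary fusion carbon and C6 the cyclopropane CH2.
Remark 2: in the key step the ring alkene comes from the C1–C2 bond of the bicycle; the C1–C5 bond common to both rings is the one that breaks.
Remark 3: the salen ligand enantiomer in step 5 is the one that leaves the (S)-epoxide unreacted, taken here to be (S,S).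

Step 1
Reactants: 1 2-methylenepropane-1,3-diol
Product: 2 2-{[tert-butyl(diphenyl)silyl]oxymethyl}prop-2-en-1-ol
Conditions: NaH (1.0 equiv), THF, 0 °C; then t-BuPh2SiCl (1.0 equiv), 0 °C to rt
Reagents that add atoms: tert-butyl(chloro)diphenylsilane, CC(C)(C)[Si](Cl)(c1ccccc1)c1ccccc1
Why: Williamson-type O-silylation of the sparingly soluble monosodium alkoxide of the symmetrical diol should stop after one silyl group, and no stereocentre is formed.

Step 2
Reactants: 2 2-{[tert-butyl(diphenyl)silyl]oxymethyl}prop-2-en-1-ol, 3 triethyl orthoacetate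
Product: 5 ethyl 4-{[tert-butyl(diphenyl)silyl]oxymethyl}pent-4-enoate, via mixed ketene acetal 4 (not isolated)
Conditions: EtCO2H (5 mol%), neat 3 (excess), 140 °C, EtOH distilled off
Reagents that add atoms: none
Why: Johnson–Claisen rearrangement, in which acid-catalysed exchange gives the mixed ketene acetal and its [3,3]-sigmatropic shift joins the ketene-acetal carbon to the terminal alkene carbon while regenerating the 1,1-disubstituted alkene, without creating a stereocentre.

Step 3
Reactants: 5 ethyl 4-{[tert-butyl(diphenyl)silyl]oxymethyl}pent-4-enoate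
Product: 6 4-{[tert-butyl(diphenyl)silyl]oxymethyl}pent-4-enal
Conditions: i-Bu2AlH (1.1 equiv), CH2Cl2, −78 °C; then H2O
Reagents that add atoms: none
Why: Partial ester reduction with one equivalent of i-Bu2AlH at −78 °C should stop at the tetrahedral aluminium hemiacetal, which releases the aldehyde on work-up, the silyl ether and alkene being inert.

Step 4
Reactants: 6 4-{[tert-butyl(diphenyl)silyl]oxymethyl}pent-4-enal
Product: 7 rac-tert-butyl{[2-methylidene-4-(oxiran-2-yl)butyl]oxy}diphenylsilane
Conditions: Me3S+ I−, n-BuLi, THF, −10 °C to rt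
Reagents that add atoms: trimethylsulfonium iodide, C[S+](C)C.[I-]
Why: Corey–Chaykovsky epoxidation, in which dimethylsulfonium methylide adds to the aldehyde and the betaine closes with loss of dimethyl sulfide to the terminal epoxide, made as the racemate on purpose.

Step 5
Reactants: 7 rac-tert-butyl{[2-methylidene-4-(oxiran-2-yl)butyl]oxy}diphenylsilane
Product: 8 tert-butyl({2-methylidene-4-[(2S)-oxiran-2-yl]butyl}oxy)diphenylsilane
Conditions: (S,S)-(salen)Co(OAc) (0.5 mol%; salen = dianion of N,N′-bis(3,5-di-tert-butylsalicylidene)cyclohexane-1,2-diamine), H2O (0.55 equiv), THF, 0 °C to rt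
Reagents that add atoms: none
Why: Hydrolytic kinetic resolution, in which the chiral cobalt salen complex hydrates one enantiomer of a terminal epoxide far faster than the other, should consume the (R)-epoxide as its diol and leave the (S)-epoxide in high enantiomeric purity (at most half of the material by design), fixing the absolute configuration of the ring fragment.

Step 6
Reactants: 8 tert-butyl({2-methylidene-4-[(2S)-oxiran-2-yl]butyl}oxy)diphenylsilane
Product: 9 (1S,2S,5S)-5-{[tert-butyl(diphenyl)silyl]oxymethyl}bicyclo[3.1.0]hexan-2-ol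
Conditions: lithium 2,2,6,6-tetramethylpiperidide (2 equiv), t-BuOMe, 0 °C to rt
Reagents that add atoms: none
Why: Intramolecular cyclopropanation by an α-lithiated terminal epoxide, a reaction type established for hex-5-enyl oxiranes including 1,1-disubstituted alkenes, in which the hindered amide lithiates the oxirane CH2 trans to the chain and the carbenoid carbon adds across the tethered alkene with inversion as its C–O bond opens, so the fixed carbinol centre dictates both cyclopropane carbons (hydroxyl trans to the cyclopropane, hence the (1S,5S) fusion).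

Step 7
Reactants: 9 (1S,2S,5S)-5-{[tert-butyl(diphenyl)silyl]oxymethyl}bicyclo[3.1.0]hexan-2-ol
Product: 10 (1S,5S)-5-{[tert-butyl(diphenyl)silyl]oxymethyl}bicyclo[3.1.0]hexan-2-one
Conditions: n-Pr4N[RuO4] (5 mol%), N-methylmorpholine N-oxide, 4 Å sieves, CH2Cl2, rt
Reagents that add atoms: none
Why: Ley–Griffith oxidation converts the secondary cyclopropylcarbinol into the ketone under neutral conditions that should not open the cyclopropane, and the cis ring fusion at C1 and C5 cannot epimerise.

Step 8
Reactants: 10 (1S,5S)-5-{[tert-butyl(diphenyl)silyl]oxymethyl}bicyclo[3.1.0]hexan-2-one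
Product: 11 (1S,2R,5S)-5-{[tert-butyl(diphenyl)silyl]oxymethyl}-2-methylbicyclo[3.1.0]hexan-2-ol
Conditions: MeMgBr, THF, −78 to 0 °C
Reagents that add atoms: methylmagnesium bromide, C[Mg]Br
Why: Grignard 1,2-addition from the face away from the cyclopropane methylene should give mainly the (2R)-carbinol, and since this centre is erased in step 9 either epimer serves.

Step 9
Reactants: 11 (1S,2R,5S)-5-{[tert-butyl(diphenyl)silyl]oxymethyl}-2-methylbicyclo[3.1.0]hexan-2-ol
Product: 12 (1S)-1-{[tert-butyl(diphenyl)silyl]oxymethyl}-4-methylcyclohex-3-en-1-ol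
Conditions: H2SO4 (0.05 M), THF/H2O (2:1), 0 °C
Reagents that add atoms: water, O
Why: Acid-catalysed loss of water from the tertiary cyclopropylcarbinol (either C2 epimer gives the same ion) leaves an empty p orbital at C2 that lies bisected to the cyclopropane, so the C1–C5 bond common to both rings breaks as C1=C2 forms, charge developing at the fully substituted C5 and not at the primary C6. The closest known reaction is the cyclopropylcarbinyl-to-homoallyl rearrangement of sabinene hydrate to terpinen-4-ol in dilute acid. The cyclohexene is not closed by a new bond but arises by ring expansion, the cleaved fusion bond merging the three- and five-membered rings so that C6 becomes ring C2 and C5 becomes ring C1 of 12. The one stereocentre of 12 is set by water bonding to C5 anti to the departing C1–C5 bond, an inversion that turns the (1S,5S) ring fusion fixed in steps 5 and 6 into (1S)-12. The step needs this capture to be concerted with ring opening, because a free 4-methylcyclohex-3-en-1-yl cation is achiral and could also take a hydride from the oxymethyl carbon; the inductively withdrawing, non-participating silyloxymethyl group on C5 disfavours that open ion and the water-rich medium at 0 °C supplies the nucleophile at once. Dilute acid should spare both the silyl ether and the product, whose tertiary carbinol lacks cyclopropyl assistance and ionises far more slowly.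

Step 10
Reactants: 12 (1S)-1-{[tert-butyl(diphenyl)silyl]oxymethyl}-4-methylcyclohex-3-en-1-ol
Product: 13 (1S)-1-(hydroxymethyl)-4-methylcyclohex-3-en-1-ol
Conditions: n-Bu4NF, THF, rt
Reagents that add atoms: none
Why: Fluoride-mediated desilylation is driven by the strong Si–F bond and should leave the tertiary alcohol, the alkene and the C1 stereocentre untouched.

Step 11
Reactants: 13 (1S)-1-(hydroxymethyl)-4-methylcyclohex-3-en-1-ol
Product: 15 (1S)-1-hydroxy-4-methylcyclohex-3-ene-1-carboxylic acid, via hydroxy aldehyde 14 (not isolated)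
Conditions: SO3·pyridine, DMSO, i-Pr2NEt, CH2Cl2, 0 °C; then NaClO2, NaH2PO4, 2-methylbut-2-ene, t-BuOH/H2O, 0 °C to rt
Reagents that add atoms: sodium chlorite, [Na+].[O-]Cl=O
Why: Parikh–Doering oxidation of the only oxidisable (primary) hydroxyl followed by Pinnick oxidation of the crude α-hydroxy aldehyde, with an alkene scavenger for hypochlorous acid, should reach the acid without touching the tertiary carbinol centre or the ring alkene.

Step 12
Reactants: 15 (1S)-1-hydroxy-4-methylcyclohex-3-ene-1-carboxylic acid
Product: 17 (1R,3S,6S)-3-hydroxy-6-methyl-7-oxabicyclo[4.1.0]heptane-3-carboxylic acid, via iodolactone 16 (not isolated)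
Conditions: I2, KI, NaHCO3, THF/H2O, 0 °C, dark; Na2S2O3; then NaOH (aq), rt; NaHSO4 to pH 3, 0 °C
Reagents that add atoms: sodium hydroxide, [Na+].[OH-]
Why: Iodolactonisation then saponification, in which reversible iodonium formation is funnelled through anti attack by the C1 carboxylate from the only face it can reach (at the more substituted C4, and attack at C3 would converge), after which hydroxide opens the lactone and the freed alkoxide displaces iodide from the back, so C1 controls both new centres and the epoxide ends cis to the carboxyl and trans to the C1 hydroxyl.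

Step 13
Reactants: 17 (1R,3S,6S)-3-hydroxy-6-methyl-7-oxabicyclo[4.1.0]heptane-3-carboxylic acid
Product: 18 S-ethyl (1R,3S,6S)-3-hydroxy-6-methyl-7-oxabicyclo[4.1.0]heptane-3-carbothioate
Conditions: EtSH, DCC, DMAP (5 mol%), CH2Cl2, 0 °C to rt
Reagents that add atoms: ethanethiol, CCS
Why: Steglich-type carbodiimide thioesterification should proceed without interference from the tertiary hydroxyl or from the epoxide, which lies on the same face as the carboxyl and so cannot be opened by it.

Step 14
Reactants: 18 S-ethyl (1R,3S,6S)-3-hydroxy-6-methyl-7-oxabicyclo[4.1.0]heptane-3-carbothioate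
Product: 19 S-ethyl (1S,3S,4S)-3-chloro-1,4-dihydroxy-4-methylcyclohexane-1-carbothioate
Conditions: LiCl, AcOH, THF, rt
Reagents that add atoms: lithium chloride, [Li+].[Cl-]
Why: Epoxide opening of SN2 type under weak acid, in which chloride attacks the secondary C3 from the face opposite the oxirane in the trans-diaxial mode (Fürst–Plattner rule) that leads directly to the chair with the thioester equatorial, places chlorine cis to the C1 hydroxyl and leaves the tertiary C4 hydroxyl trans to it.

Step 15
Reactants: 19 S-ethyl (1S,3S,4S)-3-chloro-1,4-dihydroxy-4-methylcyclohexane-1-carbothioate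
Product: 20 S-ethyl (1S,3S,4S)-4-bromo-3-chloro-1-hydroxy-4-methylcyclohexane-1-carbothioate
Conditions: HBr (33% in AcOH), CH2Cl2, 0 °C to rt
Reagents that add atoms: hydrogen bromide, Br
Why: SN1 substitution of a tertiary alcohol with neighbouring-group participation, in which the antiperiplanar axial chlorine bridges the C4 cation on its own face so that bromide enters from the face the hydroxyl left (retention at C4, bromine trans-diaxial to chlorine), while the C1 hydroxyl next to the thioester carbonyl should not ionise.

Step 16
Reactants: 21 3-chloropropanoyl chloride, 22 isopropenylmagnesium bromide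
Product: 24 5-chloro-2-methylpent-1-en-3-one, via isopropenylzinc chloride 23 (not isolated)
Conditions: ZnCl2, THF, 0 °C (22 to 23); then 21, Pd(PPh3)4 (2 mol%), 0 °C to rt
Reagents that add atoms: none
Why: Negishi acylation, in which the Grignard reagent is transmetalated to the alkenylzinc chloride and coupled with the acid chloride under palladium catalysis, should stop at the ketone and avoid the over-addition expected of the Grignard reagent itself.

Step 17
Reactants: 24 5-chloro-2-methylpent-1-en-3-one
Product: 25 (3R)-5-chloro-2-methylpent-1-en-3-ol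
Conditions: (S)-1-methyl-3,3-diphenyltetrahydro-1H,3H-pyrrolo[1,2-c][1,3,2]oxazaborole (10 mol%), catecholborane, toluene, −78 °C
Reagents that add atoms: none
Why: Corey–Bakshi–Shibata reduction, in which the oxazaborolidine binds the ketone with the isopropenyl group as the larger substituent and directs hydride from catecholborane to one carbonyl face, should set the (R)-carbinol with the (S)-catalyst while the low temperature avoids conjugate reduction and hydroboration.

Step 18
Reactants: 25 (3R)-5-chloro-2-methylpent-1-en-3-ol
Product: 26 tert-butyl{[(3R)-5-chloro-2-methylpent-1-en-3-yl]oxy}dimethylsilane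
Conditions: t-BuMe2SiCl, imidazole, DMF, rt
Reagents that add atoms: tert-butyl(chloro)dimethylsilane, CC(C)(C)[Si](C)(C)Cl
Why: Standard imidazole-promoted silylation of the secondary allylic alcohol does not involve the stereocentre.

Step 19
Reactants: 26 tert-butyl{[(3R)-5-chloro-2-methylpent-1-en-3-yl]oxy}dimethylsilane
Product: 27 tert-butyl{[(3R)-5-iodo-2-methylpent-1-en-3-yl]oxy}dimethylsilane
Conditions: NaI, acetone, reflux
Reagents that add atoms: sodium iodide, [Na+].[I-]
Why: Finkelstein exchange, an SN2 displacement of the primary chloride driven by precipitation of NaCl from acetone, provides the iodide needed for zinc insertion.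

Step 20
Reactants: 20 S-ethyl (1S,3S,4S)-4-bromo-3-chloro-1-hydroxy-4-methylcyclohexane-1-carbothioate, 27 tert-butyl{[(3R)-5-iodo-2-methylpent-1-en-3-yl]oxy}dimethylsilane
Product: 29 (4R)-1-[(1S,3S,4S)-4-bromo-3-chloro-1-hydroxy-4-methylcyclohexyl]-4-{[tert-butyl(dimethyl)silyl]oxy}-5-methylhex-5-en-1-one, via alkylzinc iodide 28 (not isolated)
Conditions: Zn dust (activated), THF, 40 °C (27 to 28, 2.5 equiv); then 20, PdCl2(PPh3)2 (5 mol%), toluene, rt
Reagents that add atoms: none
Why: Fukuyama coupling, in which zinc inserts into the primary C–I bond and the alkylzinc iodide alkylates the acylpalladium species formed from the thioester, should give the ketone under neutral conditions that tolerate the tertiary bromide, the secondary chloride, the silyl ether and (with excess zinc reagent) the free tertiary hydroxyl, without touching any stereocentre.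

Step 21
Reactants: 29 (4R)-1-[(1S,3S,4S)-4-bromo-3-chloro-1-hydroxy-4-methylcyclohexyl]-4-{[tert-butyl(dimethyl)silyl]oxy}-5-methylhex-5-en-1-one
Product: 30 (1S,3S,4S)-4-bromo-1-[(5R)-5-{[tert-butyl(dimethyl)silyl]oxy}-6-methylhepta-1,6-dien-2-yl]-3-chloro-4-methylcyclohexan-1-ol
Conditions: Cp2Ti(CH2)(Cl)AlMe2 (3 equiv), pyridine, THF/toluene, −40 to 0 °C
Reagents that add atoms: Tebbe reagent Cp2Ti(CH2)(Cl)AlMe2, C[Al-]1(C)C[Ti](C2C=CC=C2)(C2C=CC=C2)[Cl+]1
Why: Tebbe methylenation, in which the titanium methylidene released by pyridine adds to the hindered α-hydroxy ketone by [2+2] cycloaddition and cycloreverts to the 1,1-disubstituted alkene, is non-basic and should avoid the E2 loss of HBr that a phosphorus ylide would risk, with excess reagent covering the free hydroxyl.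

Step 22
Reactants: 30 (1S,3S,4S)-4-bromo-1-[(5R)-5-{[tert-butyl(dimethyl)silyl]oxy}-6-methylhepta-1,6-dien-2-yl]-3-chloro-4-methylcyclohexan-1-ol
Product: 31 (1S,3S,4S)-4-bromo-3-chloro-1-[(5R)-5-hydroxy-6-methylhepta-1,6-dien-2-yl]-4-methylcyclohexan-1-ol
Conditions: HF·pyridine, pyridine, THF, 0 °C to rt
Reagents that add atoms: none
Why: Buffered HF·pyridine cleaves the secondary silyl ether by fluoride attack at silicon without the basicity of n-Bu4NF, so the tertiary bromide, the chloride and the tertiary allylic alcohol should survive and the target is released.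

Compound list
1 | 2-methylenepropane-1,3-diol | C=C(CO)CO | starting material
2 | 2-{[tert-butyl(diphenyl)silyl]oxymethyl}prop-2-en-1-ol | C=C(CO)CO[Si](c1ccccc1)(c1ccccc1)C(C)(C)C | intermediate
3 | triethyl orthoacetate | CCOC(C)(OCC)OCC | starting material
4 | tert-butyl[(2-{[(1-ethoxyethenyl)oxy]methyl}prop-2-en-1-yl)oxy]diphenylsilane (mixed ketene acetal) | C=C(OCC)OCC(=C)CO[Si](c1ccccc1)(c1ccccc1)C(C)(C)C | intermediate
5 | ethyl 4-{[tert-butyl(diphenyl)silyl]oxymethyl}pent-4-enoate | CCOC(=O)CCC(=C)CO[Si](c1ccccc1)(c1ccccc1)C(C)(C)C | intermediate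
6 | 4-{[tert-butyl(diphenyl)silyl]oxymethyl}pent-4-enal | O=CCCC(=C)CO[Si](c1ccccc1)(c1ccccc1)C(C)(C)C | intermediate
7 | rac-tert-butyl{[2-methylidene-4-(oxiran-2-yl)butyl]oxy}diphenylsilane | C=C(CCC1CO1)CO[Si](c1ccccc1)(c1ccccc1)C(C)(C)C | intermediate
8 | tert-butyl({2-methylidene-4-[(2S)-oxiran-2-yl]butyl}oxy)diphenylsilane | C=C(CC[C@H]1CO1)CO[Si](c1ccccc1)(c1ccccc1)C(C)(C)C | intermediate
9 | (1S,2S,5S)-5-{[tert-butyl(diphenyl)silyl]oxymethyl}bicyclo[3.1.0]hexan-2-ol | CC(C)(C)[Si](OC[C@]12CC[C@H](O)[C@H]1C2)(c1ccccc1)c1ccccc1 | intermediate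
10 | (1S,5S)-5-{[tert-butyl(diphenyl)silyl]oxymethyl}bicyclo[3.1.0]hexan-2-one | CC(C)(C)[Si](OC[C@]12CCC(=O)[C@H]1C2)(c1ccccc1)c1ccccc1 | intermediate
11 | (1S,2R,5S)-5-{[tert-butyl(diphenyl)silyl]oxymethyl}-2-methylbicyclo[3.1.0]hexan-2-ol | CC(C)(C)[Si](OC[C@]12CC[C@@](C)(O)[C@H]1C2)(c1ccccc1)c1ccccc1 | intermediate
12 | (1S)-1-{[tert-butyl(diphenyl)silyl]oxymethyl}-4-methylcyclohex-3-en-1-ol | CC(C)(C)[Si](OC[C@]1(O)CCC(C)=CC1)(c1ccccc1)c1ccccc1 | intermediate
13 | (1S)-1-(hydroxymethyl)-4-methylcyclohex-3-en-1-ol | OC[C@]1(O)CCC(C)=CC1 | intermediate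
14 | (1S)-1-hydroxy-4-methylcyclohex-3-ene-1-carbaldehyde | O=C[C@]1(O)CCC(C)=CC1 | intermediate
15 | (1S)-1-hydroxy-4-methylcyclohex-3-ene-1-carboxylic acid | OC(=O)[C@]1(O)CCC(C)=CC1 | intermediate
16 | (1S,4S,6S)-4-hydroxy-6-iodo-1-methyl-2-oxabicyclo[2.2.2]octan-3-one | O=C1O[C@@]2(C)CC[C@]1(O)C[C@@H]2I | intermediate
17 | (1R,3S,6S)-3-hydroxy-6-methyl-7-oxabicyclo[4.1.0]heptane-3-carboxylic acid | OC(=O)[C@]1(O)CC[C@]2(C)O[C@@H]2C1 | intermediate
18 | S-ethyl (1R,3S,6S)-3-hydroxy-6-methyl-7-oxabicyclo[4.1.0]heptane-3-carbothioate | CCSC(=O)[C@]1(O)CC[C@]2(C)O[C@@H]2C1 | intermediate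
19 | S-ethyl (1S,3S,4S)-3-chloro-1,4-dihydroxy-4-methylcyclohexane-1-carbothioate | CCSC(=O)[C@]1(O)CC[C@](C)(O)[C@@H](Cl)C1 | intermediate
20 | S-ethyl (1S,3S,4S)-4-bromo-3-chloro-1-hydroxy-4-methylcyclohexane-1-carbothioate | CCSC(=O)[C@]1(O)CC[C@](C)(Br)[C@@H](Cl)C1 | intermediate
21 | 3-chloropropanoyl chloride | O=C(Cl)CCCl | starting material
22 | isopropenylmagnesium bromide | C=C(C)[Mg]Br | starting material
23 | (prop-1-en-2-yl)zinc chloride | C=C(C)[Zn]Cl | intermediate
24 | 5-chloro-2-methylpent-1-en-3-one | C=C(C)C(=O)CCCl | intermediate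
25 | (3R)-5-chloro-2-methylpent-1-en-3-ol | C=C(C)[C@H](O)CCCl | intermediate
26 | tert-butyl{[(3R)-5-chloro-2-methylpent-1-en-3-yl]oxy}dimethylsilane | C=C(C)[C@H](O[Si](C)(C)C(C)(C)C)CCCl | intermediate
27 | tert-butyl{[(3R)-5-iodo-2-methylpent-1-en-3-yl]oxy}dimethylsilane | C=C(C)[C@H](O[Si](C)(C)C(C)(C)C)CCI | intermediate
28 | {(3R)-3-[tert-butyl(dimethyl)silyl]oxy-4-methylpent-4-en-1-yl}zinc iodide | C=C(C)[C@H](O[Si](C)(C)C(C)(C)C)CC[Zn]I | intermediate
29 | (4R)-1-[(1S,3S,4S)-4-bromo-3-chloro-1-hydroxy-4-methylcyclohexyl]-4-{[tert-butyl(dimethyl)silyl]oxy}-5-methylhex-5-en-1-one | C=C(C)[C@H](O[Si](C)(C)C(C)(C)C)CCC(=O)[C@]1(O)CC[C@](C)(Br)[C@@H](Cl)C1 | intermediate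
30 | (1S,3S,4S)-4-bromo-1-[(5R)-5-{[tert-butyl(dimethyl)silyl]oxy}-6-methylhepta-1,6-dien-2-yl]-3-chloro-4-methylcyclohexan-1-ol | C=C(C)[C@H](O[Si](C)(C)C(C)(C)C)CCC(=C)[C@]1(O)CC[C@](C)(Br)[C@@H](Cl)C1 | intermediate
31 | (1S,3S,4S)-4-bromo-3-chloro-1-[(5R)-5-hydroxy-6-methylhepta-1,6-dien-2-yl]-4-methylcyclohexan-1-ol | C=C(C)[C@H](O)CCC(=C)[C@]1(O)CC[C@](C)(Br)[C@@H](Cl)C1 | target

Total step count: 22 steps.
Longest linear sequence: 18 steps (steps 1 to 15, then 20 to 22); steps 16 to 19 build the side-chain iodide.

Steps most likely to fail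

Step 9 (key step). Ionisation may run ahead of water capture, so that a free, achiral ring cation erodes the enantiomeric purity, loses a proton to dienes or takes a hydride from the oxymethyl carbon. The fallback sets out from 11 and comes back to the route at 13; it replaces external water by an oxygen delivered from within the substituent. Desilylation with n-Bu4NF should give (1S,2R,5S)-5-(hydroxymethyl)-2-methylbicyclo[3.1.0]hexan-2-ol F1, and acetylation of the primary hydroxyl (Ac2O, pyridine) the ester [(1S,4R,5S)-4-hydroxy-4-methylbicyclo[3.1.0]hexan-1-yl]methyl acetate F2. On ionisation in dilute aqueous acid the acetate carbonyl oxygen, held next to the fusion carbon, should open the cyclopropane from the back (neighbouring-group participation, inversion at that carbon) to the cation (5S)-2,8-dimethyl-1,3-dioxaspiro[4.5]dec-7-en-2-ylium F3. Water adds to F3 at the acyl carbon, not at the stereocentre, to give [(1S)-1-hydroxy-4-methylcyclohex-3-en-1-yl]methyl acetate F4, and methanolysis (K2CO3, MeOH) returns 13. The acyloxymethyl group is also more electron-poor than the silyl ether, which further disfavours the open cation.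

Step 14. Regioselectivity may erode through chloride entry at the tertiary C4, or the C1 hydroxyl may attack C4 across the ring and form a bridged ether. The fallback sets out from 15 and comes back at 20, bypassing steps 12 to 15; regiochemistry is then fixed by a tether instead of by the conformation of an epoxide. Chlorolactonisation (1,3-dichloro-5,5-dimethylhydantoin, NaHCO3, CH2Cl2/H2O) should let the C1 carboxylate capture the chloronium ion at the more substituted C4, giving (1S,4S,6S)-6-chloro-4-hydroxy-1-methyl-2-oxabicyclo[2.2.2]octan-3-one F5 with chlorine on the face opposite the tether. HBr in AcOH should then cleave the bridged C4–O bond with participation of the antiperiplanar chlorine to (1S,3S,4S)-4-bromo-3-chloro-1-hydroxy-4-methylcyclohexane-1-carboxylic acid F6, and DCC/EtSH converts F6 into 20. This detour is less controlled in the chlorination, because chloronium formation is not reversible, which is why it is not the main route.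

Step 21. The Lewis-acidic aluminium by-product may trigger ionisation or elimination at the tertiary bromide, the metal alkoxide of the α-hydroxy ketone may undergo α-ketol rearrangement, or the reaction may stall because the free hydroxyl consumes reagent. The fallback sets out from 29 and comes back at 31; it replaces the titanium carbene by a Peterson olefination. Me3SiCH2MgCl premixed with CeCl3 (THF, −78 °C) should add to the ketone as a weakly basic organocerium reagent and give (5R)-2-[(1S,3S,4S)-4-bromo-3-chloro-1-hydroxy-4-methylcyclohexyl]-5-{[tert-butyl(dimethyl)silyl]oxy}-6-methyl-1-(trimethylsilyl)hept-6-en-2-ol F7 as a mixture of C2 epimers. HF·pyridine should then effect the acid-type anti elimination of the β-hydroxysilane to the 1,1-disubstituted alkene and cleave the silyl ether in the same operation, giving 31 directly.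

Further compounds
F1 | step 9 | (1S,2R,5S)-5-(hydroxymethyl)-2-methylbicyclo[3.1.0]hexan-2-ol | OC[C@]12CC[C@@](C)(O)[C@H]1C2
F2 | step 9 | [(1S,4R,5S)-4-hydroxy-4-methylbicyclo[3.1.0]hexan-1-yl]methyl acetate | CC(=O)OC[C@]12CC[C@@](C)(O)[C@H]1C2
F3 | step 9 | (5S)-2,8-dimethyl-1,3-dioxaspiro[4.5]dec-7-en-2-ylium | CC1=[O+][C@@]2(CO1)CCC(C)=CC2
F4 | step 9 | [(1S)-1-hydroxy-4-methylcyclohex-3-en-1-yl]methyl acetate | CC(=O)OC[C@]1(O)CCC(C)=CC1
F5 | step 14 | (1S,4S,6S)-6-chloro-4-hydroxy-1-methyl-2-oxabicyclo[2.2.2]octan-3-one | O=C1O[C@@]2(C)CC[C@]1(O)C[C@@H]2Cl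
F6 | step 14 | (1S,3S,4S)-4-bromo-3-chloro-1-hydroxy-4-methylcyclohexane-1-carboxylic acid | OC(=O)[C@]1(O)CC[C@](C)(Br)[C@@H](Cl)C1
F7 | step 21 | (5R)-2-[(1S,3S,4S)-4-bromo-3-chloro-1-hydroxy-4-methylcyclohexyl]-5-{[tert-butyl(dimethyl)silyl]oxy}-6-methyl-1-(trimethylsilyl)hept-6-en-2-ol | C=C(C)[C@H](O[Si](C)(C)C(C)(C)C)CCC(O)(C[Si](C)(C)C)[C@]1(O)CC[C@](C)(Br)[C@@H](Cl)C1
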